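(The runs are simulated for substances that don't exist.)

The easy step comes first: red repeats the charge of oak in a closed flask, so the oak readings at the same time are red's readings in advance.

| setting | oak | ash | grey | red | blue | ochre |
|---|---|---|---|---|---|---|
| starting material | 0.10 M | 0.20 M | 0.10 M | 0.10 M | 0.10 M (fed, over 3.20 h) | 0.10 M |
| free catalyst | 1 mM | 1 mM | 1.0 mM | 1.0 mM | 1.0 mM | 1.0 mM |
| impurity | 0.70 mM | 0.70 mM | 0.70 mM | 0.70 mM | 0.70 mM | 0.70 mM |
| remark | run made earlier | run made earlier | a single well-mixed tank run continuously and read at steady state, 20.0 h in it on average | a closed flask charged with all of it at once and left for 4.0 h | all but starting material at the start; starting material goes in evenly over 3.20 h, the run ends at 4.0 h | one stirred flow tank at steady state, fed with the mixture as stated, mean residence time 4.0 h |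
| time |  |  |  | 4.0 h | 4.0 h |  |

oak run (percent of the starting material charged)

| time / h | product / % | starting material / % |
|---|---|---|
| 0.333 | 0.9 | 98.5 |
| 0.500 | 1.2 | 99.4 |
| 0.667 | 1.1 | 98.2 |
| 1.00 | 1.2 | 98.3 |
| 1.50 | 3.1 | 97.1 |
| 2.50 | 5.1 | 96.2 |
| 4.00 | 7.7 | 93.1 |

ash run (percent of the starting material charged)

| time / min | product / % | starting material / % |
|---|---|---|
| 3.00 | 0 | 99.6 |
| 6.00 | 0 | 99.9 |
| 10.0 | 0 | 99.9 |
| 15.0 | 0.8 | 99.6 |
| 20.0 | 1.3 | 100.3 |
| 25.0 | 0 | 99.4 |

(each reading ± 0.5 percentage points)

- the stated concentrations are those of everything mixed, before any reaction; amounts are the same in each set-up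
- the feed brings no volume worth counting
- the earlier runs were made in a closed, stirred flask

* the set-up with the highest amount of product at the outlet or at the end, in percent of the starting material put in ("none" if the first two lie within 2 percentage points) (grey / red / blue / ochre / none)
* amount of product at the outlet or at the end, in percent of the starting material put in, grey
* amount of product at the outlet or at the end, in percent of the starting material put in, red
* amount of product at the outlet or at the end, in percent of the starting material put in, blue
* amount of product at the outlet or at the end, in percent of the starting material put in, ochre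

Slowly, then, through oak. In the first instants the impurity may take free catalyst one for one. Its 0.70 mM is less than the 1 mM of catalyst charged, so 0.300 mM of working catalyst stays in the oak flask; this is a guess from the charge, since no reading is that early. Through the middle, between 1.00 h and 2.50 h, product climbs from 1.2% to 5.1% at a roughly even pace. At 4.00 h oak holds 7.7% of product with 93.1% of starting material still there, and ash, stopped at 25.0 min, is too short to test the order. Taken as first order in starting material (pseudo-first-order, the working catalyst constant), oak gives a rate constant of 0.0200 /h. Divided by the working catalyst, this is the specific rate, the rate constant per unit of working catalyst, 0.0185 /M/s.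

The time scale 50.0 h is far longer than 4.0 h, so my reckoning turns on the time that starting material spends with catalyst. My own reckoning gives 7.70% for red. Blue, whose feed gives a mean stay of 2.40 h, comes to 4.69%. The tanks follow k·τ/(1 + k·τ), with 7.42% for ochre and 28.6% for grey, which is more than any other.

The forecast gives 30% for grey, 7.8% for red, 5% for blue and 7.4% for ochre, and ends: “Grey wins clearly.”

The simulation names grey, with 28.8% for grey, 7.40% for red, 4.67% for blue and 7.24% for ochre.

    starting material + free catalyst ⇌ catalyst intermediate (K = 3.80 /M, k = 0.0790 /M/s)
    free catalyst + impurity → spent catalyst (k = 44.0 /M/s)
    catalyst intermediate → free catalyst + product (k = 0.00820 /s)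

Blue ends at 4.67% partly through the reaction of free catalyst with impurity, together with the length of the run: without that reaction blue gives 14.7%, and left ten times as long it gives 54.2%. In blue at 4.00 h, spent catalyst stands at 70.0% of the catalyst charged. The neighbour of blue, with 1.7 × 10⁻⁴ M of impurity, has 0.830 mM of working catalyst by the one-for-one reckoning, so the specific rate over the mean stay gives 12.5%, and that flask holds 12.4% of product at 4.00 h.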